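**Plan**

- Numbering: C1 is the quaternary carbinol carbon carrying the C7H2OBz arm, C2 the CH(OBz), C3=C4 the ring alkene, C5 and C6 the CH(OH) carbons (ring A = C1–C6). The O–C7–C1–C2–O array is a β-hydroxy ketone in disguise, i.e. a 2-isoxazoline fused to ring A at C1–C2, and C1–C6–C5–C4 with its threo diol on C6/C5 is the carbon chain of D-tartaric acid.
- Retrosynthesis: remove the two benzoates and the C2–H (back to a C2 enone), re-close N–O to the isoxazoline, then cut C1–C2 and C7–O together (intramolecular nitrile oxide cycloaddition onto a C1=C7 silyl enol ether), then C3=C4 (Still–Gennari) and C1–C7 (MeMgBr on a Weinreb amide).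
- Forward: the tartrate acetonide is desymmetrised through its bis-Weinreb amide (methyl ketone, then silyl enol ether on one side; aldehyde, Z-enoate, Z-enal oxime on the other). One cycloaddition then closes ring A and the isoxazoline together.
- End game: N–O cleavage, C7 benzoylation, desilylation, directed reduction at C2, C2 benzoylation, acetonide hydrolysis.
- Stereochemistry: C5 and C6 come from D-tartrate; C1 is set in the cycloaddition by the trans-acetonide; C2 is set by hydride delivery from the C1 hydroxyl.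

Key step: step 10

Assumption: oxime 12 may form as a mixture of C=N isomers; both are oxidised to the same nitrile oxide, so this geometry is left open in its SMILES.

**Route**

Step 1
Reactants: 1 diethyl D-tartrate
Product: 2 diethyl (4S,5S)-2,2-dimethyl-1,3-dioxolane-4,5-dicarboxylate
Conditions: Me2C(OMe)2, TsOH·H2O (cat.), CH2Cl2, reflux
Reagents that add atoms: 2,2-dimethoxypropane, COC(C)(C)OC
Why: Acid-catalysed transacetalisation (acetonide formation) of the threo 1,2-diol should give the trans-disubstituted dioxolane without touching either stereocentre.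

Step 2
Reactants: 2 diethyl (4S,5S)-2,2-dimethyl-1,3-dioxolane-4,5-dicarboxylate
Product: 3 (4S,5S)-N4,N5-dimethoxy-N4,N5,2,2-tetramethyl-1,3-dioxolane-4,5-dicarboxamide
Conditions: MeNH(OMe)·HCl, i-PrMgCl, THF, −20 → 0 °C
Reagents that add atoms: N,O-dimethylhydroxylamine hydrochloride, CNOC.Cl
Why: Ester aminolysis by the magnesium amide of N,O-dimethylhydroxylamine (Weinreb amide formation) is standard for α-alkoxy esters and should convert both esters while the C2-symmetric trans-dioxolane stays intact.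

Step 3
Reactants: 3 (4S,5S)-N4,N5-dimethoxy-N4,N5,2,2-tetramethyl-1,3-dioxolane-4,5-dicarboxamide; 4 methylmagnesium bromide
Product: 5 (4S,5S)-5-acetyl-N-methoxy-N,2,2-trimethyl-1,3-dioxolane-4-carboxamide
Conditions: MeMgBr (1.2 equiv), THF, −15 °C; aq. NH4Cl
Reagents that add atoms: methylmagnesium bromide (4), C[Mg]Br
Why: Weinreb ketone synthesis: the amide takes up one equivalent of Grignard reagent and releases the ketone only on work-up, so a small excess of MeMgBr at low temperature should convert one of the two equivalent amides into the methyl ketone (C7 introduced) and leave the other.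

Step 4
Reactants: 5 (4S,5S)-5-acetyl-N-methoxy-N,2,2-trimethyl-1,3-dioxolane-4-carboxamide
Product: 6 (4S,5S)-5-[1-(tert-butyldimethylsilyloxy)ethenyl]-N-methoxy-N,2,2-trimethyl-1,3-dioxolane-4-carboxamide
Conditions: TBSOTf, Et3N, CH2Cl2, −78 → 0 °C
Reagents that add atoms: tert-butyldimethylsilyl triflate, CC(C)(C)[Si](C)(C)OS(=O)(=O)C(F)(F)F
Why: Soft enolisation (silyl triflate/amine silyl enol ether formation) should remove a proton from the unhindered methyl group and not from the dioxolane C–H, giving the 1,1-disubstituted enol ether C1=C7 without strong base near the amide or the stereocentres.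

Step 5
Reactants: 6 (4S,5S)-5-[1-(tert-butyldimethylsilyloxy)ethenyl]-N-methoxy-N,2,2-trimethyl-1,3-dioxolane-4-carboxamide
Product: 7 (4S,5S)-5-[1-(tert-butyldimethylsilyloxy)ethenyl]-2,2-dimethyl-1,3-dioxolane-4-carbaldehyde
Conditions: i-Bu2AlH, THF, −78 °C; aq. potassium sodium tartrate
Reagents that add atoms: none
Why: Weinreb amide reduction: i-Bu2AlH delivers one hydride and the aldehyde appears only on work-up, so over-reduction is avoided, and the silyl enol ether is inert to hydride and to the near-neutral work-up.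

Step 6
Reactants: 7 (4S,5S)-5-[1-(tert-butyldimethylsilyloxy)ethenyl]-2,2-dimethyl-1,3-dioxolane-4-carbaldehyde; 8 methyl bis(2,2,2-trifluoroethyl)phosphonoacetate
Product: 9 methyl (2Z)-3-{(4R,5S)-5-[1-(tert-butyldimethylsilyloxy)ethenyl]-2,2-dimethyl-1,3-dioxolan-4-yl}prop-2-enoate
Conditions: KN(SiMe3)2, 18-crown-6, THF, −78 °C
Reagents that add atoms: methyl bis(2,2,2-trifluoroethyl)phosphonoacetate (8), COC(=O)CP(=O)(OCC(F)(F)F)OCC(F)(F)F
Why: Still–Gennari olefination: fast, irreversible elimination from the trifluoroethyl phosphonate adduct under dissociating conditions should give the Z-enoate (C3=C4), the geometry the ring closure needs; the C4 descriptor changes from S to R by CIP priority only.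

Step 7
Reactants: 9 methyl (2Z)-3-{(4R,5S)-5-[1-(tert-butyldimethylsilyloxy)ethenyl]-2,2-dimethyl-1,3-dioxolan-4-yl}prop-2-enoate
Product: 10 (2Z)-3-{(4R,5S)-5-[1-(tert-butyldimethylsilyloxy)ethenyl]-2,2-dimethyl-1,3-dioxolan-4-yl}prop-2-en-1-ol
Conditions: i-Bu2AlH (2.5 equiv), CH2Cl2, −78 °C; aq. potassium sodium tartrate
Reagents that add atoms: none
Why: 1,2-Reduction of an enoate by i-Bu2AlH should give the allylic alcohol without conjugate reduction or Z/E isomerisation.

Step 8
Reactants: 10 (2Z)-3-{(4R,5S)-5-[1-(tert-butyldimethylsilyloxy)ethenyl]-2,2-dimethyl-1,3-dioxolan-4-yl}prop-2-en-1-ol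
Product: 11 (2Z)-3-{(4R,5S)-5-[1-(tert-butyldimethylsilyloxy)ethenyl]-2,2-dimethyl-1,3-dioxolan-4-yl}prop-2-enal
Conditions: activated MnO2, CH2Cl2, rt; used at once
Reagents that add atoms: none
Why: MnO2 oxidation of an allylic alcohol runs under neutral, non-aqueous conditions, which should preserve the Z geometry and the acid-sensitive silyl enol ether.

Step 9
Reactants: 11 (2Z)-3-{(4R,5S)-5-[1-(tert-butyldimethylsilyloxy)ethenyl]-2,2-dimethyl-1,3-dioxolan-4-yl}prop-2-enal
Product: 12 (2Z)-3-{(4R,5S)-5-[1-(tert-butyldimethylsilyloxy)ethenyl]-2,2-dimethyl-1,3-dioxolan-4-yl}prop-2-enal oxime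
Conditions: NH2OH·HCl, NaHCO3, EtOH/H2O, 0 °C
Reagents that add atoms: hydroxylamine hydrochloride, NO.Cl
Why: Oxime condensation of the aldehyde is fast at 0 °C, and the bicarbonate buffer should spare the silyl enol ether and the Z-alkene.

Step 10
Reactants: 12 (2Z)-3-{(4R,5S)-5-[1-(tert-butyldimethylsilyloxy)ethenyl]-2,2-dimethyl-1,3-dioxolan-4-yl}prop-2-enal oxime
Product: 15 tricyclic isoxazoline (1S,5R,6S) carrying C1–OTBS cis to O6, via hydroximoyl chloride 13 (not isolated), via nitrile oxide 14 (not isolated)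
Conditions: aq. NaOCl, Et3N (cat.), CH2Cl2, 0 °C → rt, 0.01 M, slow addition of 12
Reagents that add atoms: none
Why: Hypochlorite chlorinates the aldoxime to hydroximoyl chloride 13, base removes HCl to give nitrile oxide 14, and the dipole adds across the tethered C1=C7 enol ether in a concerted, suprafacial [3+2] cycloaddition that forms C2–C1 and O–C7 together. The closest known reaction type is the intramolecular nitrile oxide–alkene cycloaddition of hex-5-enyl nitrile oxides to cyclohexane-fused 2-isoxazolines, together with the known intermolecular addition of nitrile oxides to silyl enol ethers. Ring A closes in a 6-exo mode by attack of the dipole carbon C2 on the internal alkene carbon C1 through the four-atom tether C3–C6, and the isoxazoline closes as the fused five-membered ring by O–C7 bonding; the bridged alternative (C2–C7) would need a seven-membered ring with a bridgehead C=N, so the tether should override the usual electronic preference of enol ethers. The single new stereocentre, C1, is set by the trans-acetonide: it holds the oxygens on C5 and C6 (O5, O6) pseudo-equatorial, C7 must lie close to the plane of the C2–N–O dipole, and the silyloxy group is therefore pseudo-axial and cis to O6 (1S). The step needs oxime oxidation to outrun attack of hypochlorite on the enol ether and ring closure to outrun furoxan formation; the basic two-phase medium at 0 °C, the bulky silyl group, high dilution, and the Z-alkene and dioxolane that hold the two ends close should secure both.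

Step 11
Reactants: 15 tricyclic isoxazoline (1S,5R,6S)
Product: 17 (1S,5R,6S)-1-(tert-butyldimethylsilyloxy)-1-(hydroxymethyl)-5,6-(isopropylidenedioxy)cyclohex-3-en-2-one, via hydroxy imine 16 (not isolated)
Conditions: Mo(CO)6, MeCN/H2O (15:1), 80 °C
Reagents that add atoms: water, O
Why: Reductive N–O cleavage of a 2-isoxazoline by Mo(CO)6 (zerovalent molybdenum) in wet acetonitrile gives the β-hydroxy imine, which hydrolyses in the flask to the C2 enone and the C7 alcohol; no hydrogenation is involved, so C3=C4 survives, and the quaternary C1 blocks enolisation and dehydration.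

Step 12
Reactants: 17 (1S,5R,6S)-1-(tert-butyldimethylsilyloxy)-1-(hydroxymethyl)-5,6-(isopropylidenedioxy)cyclohex-3-en-2-one
Product: 18 [(1S,5R,6S)-1-(tert-butyldimethylsilyloxy)-5,6-(isopropylidenedioxy)-2-oxocyclohex-3-en-1-yl]methyl benzoate
Conditions: BzCl, pyridine, DMAP (cat.), CH2Cl2, 0 °C
Reagents that add atoms: benzoyl chloride, O=C(Cl)c1ccccc1
Why: DMAP-catalysed acylation of the only free hydroxyl (primary C7–OH) installs the first benzoate and removes C7–OH as a competing directing group for the later reduction.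

Step 13
Reactants: 18 [(1S,5R,6S)-1-(tert-butyldimethylsilyloxy)-5,6-(isopropylidenedioxy)-2-oxocyclohex-3-en-1-yl]methyl benzoate
Product: 19 [(1S,5R,6S)-1-hydroxy-5,6-(isopropylidenedioxy)-2-oxocyclohex-3-en-1-yl]methyl benzoate
Conditions: Bu4NF, AcOH, THF, 0 °C → rt
Reagents that add atoms: none
Why: Fluoride-mediated desilylation of the α-keto tertiary silyl ether; the acetic acid buffer should prevent alkoxide-driven benzoyl migration and α-ketol rearrangement.

Step 14
Reactants: 19 [(1S,5R,6S)-1-hydroxy-5,6-(isopropylidenedioxy)-2-oxocyclohex-3-en-1-yl]methyl benzoate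
Product: 20 [(1R,2S,5R,6S)-1,2-dihydroxy-5,6-(isopropylidenedioxy)cyclohex-3-en-1-yl]methyl benzoate
Conditions: Me4NBH(OAc)3, MeCN/AcOH (1:1), −25 °C
Reagents that add atoms: none
Why: Hydroxyl-directed reduction (Evans–Saksena type): the axial C1–OH exchanges onto boron and delivers hydride to the C2 carbonyl from its own face, so the new C2–OH should be trans to C1–OH (2S); the reagent is too weak to reduce the enone intermolecularly, and the C1 descriptor changes to R by CIP priority only.

Step 15
Reactants: 20 [(1R,2S,5R,6S)-1,2-dihydroxy-5,6-(isopropylidenedioxy)cyclohex-3-en-1-yl]methyl benzoate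
Product: 21 [(1R,2S,5R,6S)-2-(benzoyloxy)-1-hydroxy-5,6-(isopropylidenedioxy)cyclohex-3-en-1-yl]methyl benzoate
Conditions: BzCl (1.2 equiv), pyridine, DMAP (cat.), CH2Cl2, 0 °C
Reagents that add atoms: benzoyl chloride, O=C(Cl)c1ccccc1
Why: Selective acylation: the secondary allylic C2–OH should be esterified while the hindered tertiary C1–OH stays free.

Step 16
Reactants: 21 [(1R,2S,5R,6S)-2-(benzoyloxy)-1-hydroxy-5,6-(isopropylidenedioxy)cyclohex-3-en-1-yl]methyl benzoate
Product: 22 [(1S,2S,5R,6S)-2-(benzoyloxy)-1,5,6-trihydroxycyclohex-3-en-1-yl]methyl benzoate (CNP0141358.1)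
Conditions: AcOH/H2O (4:1), 40 °C
Reagents that add atoms: none
Why: Acid-catalysed acetal hydrolysis: the strained trans-fused dioxolane should open under conditions mild enough to leave both benzoates in place and the allylic C–O bonds un-ionised.

**Compound list** (ring compounds 15–22 use the C1–C7 numbering of the plan)

1 | diethyl D-tartrate, diethyl (2S,3S)-2,3-dihydroxybutanedioate | CCOC(=O)[C@@H](O)[C@H](O)C(=O)OCC | starting material
2 | diethyl (4S,5S)-2,2-dimethyl-1,3-dioxolane-4,5-dicarboxylate | CCOC(=O)[C@H]1OC(C)(C)O[C@@H]1C(=O)OCC | intermediate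
3 | (4S,5S)-N4,N5-dimethoxy-N4,N5,2,2-tetramethyl-1,3-dioxolane-4,5-dicarboxamide | CON(C)C(=O)[C@H]1OC(C)(C)O[C@@H]1C(=O)N(C)OC | intermediate
4 | methylmagnesium bromide | C[Mg]Br | starting material
5 | (4S,5S)-5-acetyl-N-methoxy-N,2,2-trimethyl-1,3-dioxolane-4-carboxamide | CON(C)C(=O)[C@H]1OC(C)(C)O[C@@H]1C(C)=O | intermediate
6 | (4S,5S)-5-[1-(tert-butyldimethylsilyloxy)ethenyl]-N-methoxy-N,2,2-trimethyl-1,3-dioxolane-4-carboxamide | CON(C)C(=O)[C@H]1OC(C)(C)O[C@@H]1C(=C)O[Si](C)(C)C(C)(C)C | intermediate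
7 | (4S,5S)-5-[1-(tert-butyldimethylsilyloxy)ethenyl]-2,2-dimethyl-1,3-dioxolane-4-carbaldehyde | O=C[C@H]1OC(C)(C)O[C@@H]1C(=C)O[Si](C)(C)C(C)(C)C | intermediate
8 | methyl bis(2,2,2-trifluoroethyl)phosphonoacetate | COC(=O)CP(=O)(OCC(F)(F)F)OCC(F)(F)F | starting material
9 | methyl (2Z)-3-{(4R,5S)-5-[1-(tert-butyldimethylsilyloxy)ethenyl]-2,2-dimethyl-1,3-dioxolan-4-yl}prop-2-enoate | COC(=O)/C=C\[C@H]1OC(C)(C)O[C@@H]1C(=C)O[Si](C)(C)C(C)(C)C | intermediate
10 | (2Z)-3-{(4R,5S)-5-[1-(tert-butyldimethylsilyloxy)ethenyl]-2,2-dimethyl-1,3-dioxolan-4-yl}prop-2-en-1-ol | OC/C=C\[C@H]1OC(C)(C)O[C@@H]1C(=C)O[Si](C)(C)C(C)(C)C | intermediate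
11 | (2Z)-3-{(4R,5S)-5-[1-(tert-butyldimethylsilyloxy)ethenyl]-2,2-dimethyl-1,3-dioxolan-4-yl}prop-2-enal | O=C/C=C\[C@H]1OC(C)(C)O[C@@H]1C(=C)O[Si](C)(C)C(C)(C)C | intermediate
12 | (2Z)-3-{(4R,5S)-5-[1-(tert-butyldimethylsilyloxy)ethenyl]-2,2-dimethyl-1,3-dioxolan-4-yl}prop-2-enal oxime (C=N geometry open) | ON=C/C=C\[C@H]1OC(C)(C)O[C@@H]1C(=C)O[Si](C)(C)C(C)(C)C | intermediate
13 | (2Z)-N-hydroxy-3-{(4R,5S)-5-[1-(tert-butyldimethylsilyloxy)ethenyl]-2,2-dimethyl-1,3-dioxolan-4-yl}prop-2-enimidoyl chloride | ON=C(Cl)/C=C\[C@H]1OC(C)(C)O[C@@H]1C(=C)O[Si](C)(C)C(C)(C)C | intermediate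
14 | (2Z)-3-{(4R,5S)-5-[1-(tert-butyldimethylsilyloxy)ethenyl]-2,2-dimethyl-1,3-dioxolan-4-yl}prop-2-enenitrile N-oxide | [O-][N+]#C/C=C\[C@H]1OC(C)(C)O[C@@H]1C(=C)O[Si](C)(C)C(C)(C)C | intermediate
15 | tricyclic isoxazoline (1S,5R,6S): cyclohex-3-ene ring A fused at C1–C2 to the 2-isoxazoline C2=N–O–C7H2–C1 and at C5/C6 to the trans isopropylidene acetal; C1–OTBS cis to O6 and trans to O5 | CC(C)(C)[Si](C)(C)O[C@]12CON=C1C=C[C@H]1OC(C)(C)O[C@@H]12 | intermediate
16 | (1S,5R,6S)-1-(tert-butyldimethylsilyloxy)-1-(hydroxymethyl)-5,6-(isopropylidenedioxy)cyclohex-3-en-2-imine | CC(C)(C)[Si](C)(C)O[C@]1(CO)C(=N)C=C[C@H]2OC(C)(C)O[C@@H]21 | intermediate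
17 | (1S,5R,6S)-1-(tert-butyldimethylsilyloxy)-1-(hydroxymethyl)-5,6-(isopropylidenedioxy)cyclohex-3-en-2-one | CC(C)(C)[Si](C)(C)O[C@]1(CO)C(=O)C=C[C@H]2OC(C)(C)O[C@@H]21 | intermediate
18 | [(1S,5R,6S)-1-(tert-butyldimethylsilyloxy)-5,6-(isopropylidenedioxy)-2-oxocyclohex-3-en-1-yl]methyl benzoate | CC(C)(C)[Si](C)(C)O[C@]1(COC(=O)c3ccccc3)C(=O)C=C[C@H]2OC(C)(C)O[C@@H]21 | intermediate
19 | [(1S,5R,6S)-1-hydroxy-5,6-(isopropylidenedioxy)-2-oxocyclohex-3-en-1-yl]methyl benzoate | O[C@]1(COC(=O)c3ccccc3)C(=O)C=C[C@H]2OC(C)(C)O[C@@H]21 | intermediate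
20 | [(1R,2S,5R,6S)-1,2-dihydroxy-5,6-(isopropylidenedioxy)cyclohex-3-en-1-yl]methyl benzoate (C2–OH trans to C1–OH) | O[C@]1(COC(=O)c3ccccc3)[C@@H](O)C=C[C@H]2OC(C)(C)O[C@@H]21 | intermediate
21 | [(1R,2S,5R,6S)-2-(benzoyloxy)-1-hydroxy-5,6-(isopropylidenedioxy)cyclohex-3-en-1-yl]methyl benzoate | O[C@]1(COC(=O)c3ccccc3)[C@@H](OC(=O)c3ccccc3)C=C[C@H]2OC(C)(C)O[C@@H]21 | intermediate
22 | [(1S,2S,5R,6S)-2-(benzoyloxy)-1,5,6-trihydroxycyclohex-3-en-1-yl]methyl benzoate, CNP0141358.1 | O=C(OC[C@@]1(O)[C@@H](OC(=O)c2ccccc2)C=C[C@@H](O)[C@@H]1O)c1ccccc1 | target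

**Step count**

Total: 16 steps. Longest linear sequence: 16 steps (1 to 22).

**Steps most likely to fail**

1. Step 10 (key cycloaddition). Hypochlorite may attack the electron-rich silyl enol ether (chlorination or loss of silicon) alongside oxime oxidation, or the nitrile oxide may dimerise to a furoxan if the electronically mismatched ring closure is slow. The fallback makes the same dipole without any oxidant, by dehydration of a primary nitro compound. It sets out from allylic alcohol 10. Mesylation (MsCl, Et3N, CH2Cl2, −30 °C) should give the Z-allylic mesylate F1, LiBr in THF the Z-allylic bromide F2, and NaNO2 with urea in DMF (Kornblum substitution) the Z-allylic nitro compound F3. Mukaiyama dehydration (PhNCO, Et3N cat., benzene, rt) should then release nitrile oxide 14 slowly and at low stationary concentration, and the route is rejoined at cycloadduct 15.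

2. Step 8 (Z-enal). The enal may isomerise from Z to E on MnO2 or during oximation, and the E isomer cannot reach C1. The fallback never liberates the enal. It sets out from aldehyde 7. A Z-selective Horner–Wadsworth–Emmons olefination with diphenyl cyanomethylphosphonate (KOt-Bu, THF, −78 °C) should give the Z-enenitrile F4. Reduction with i-Bu2AlH (toluene, −78 °C) should stop at the N-aluminated aldimine F5, which is quenched cold with NH2OH·HCl/NaOAc in MeOH so that transimination gives the oxime directly. The route is rejoined at oxime 12.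

3. Step 14 (directed reduction). Intermolecular hydride attack from the face opposite the axial C1–OH, or conjugate reduction, may compete with the directed delivery and erode facial selectivity at C2. The fallback sets C2 by inversion instead of by direction. It sets out from silyl ether 18. Luche reduction (NaBH4, CeCl3·7H2O, MeOH, −78 °C) should add hydride anti to the axial silyloxy group and give the C2-epimeric allylic alcohol F6 (C2–OH cis to C1–OTBS). Mitsunobu esterification with benzoic acid (PPh3, DIAD, toluene, 0 °C) should invert C2 and install the benzoate in one operation, giving the silylated dibenzoate F7. Bu4NF/AcOH in THF then removes the silyl group, and the route is rejoined at 21.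

**Further compounds**

F1 | step 10 | (2Z)-3-{(4R,5S)-5-[1-(tert-butyldimethylsilyloxy)ethenyl]-2,2-dimethyl-1,3-dioxolan-4-yl}prop-2-en-1-yl methanesulfonate | CS(=O)(=O)OC/C=C\[C@H]1OC(C)(C)O[C@@H]1C(=C)O[Si](C)(C)C(C)(C)C
F2 | step 10 | (4R,5S)-4-[(1Z)-3-bromoprop-1-en-1-yl]-5-[1-(tert-butyldimethylsilyloxy)ethenyl]-2,2-dimethyl-1,3-dioxolane | BrC/C=C\[C@H]1OC(C)(C)O[C@@H]1C(=C)O[Si](C)(C)C(C)(C)C
F3 | step 10 | (4R,5S)-5-[1-(tert-butyldimethylsilyloxy)ethenyl]-2,2-dimethyl-4-[(1Z)-3-nitroprop-1-en-1-yl]-1,3-dioxolane | O=[N+]([O-])C/C=C\[C@H]1OC(C)(C)O[C@@H]1C(=C)O[Si](C)(C)C(C)(C)C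
F4 | step 8 | (2Z)-3-{(4R,5S)-5-[1-(tert-butyldimethylsilyloxy)ethenyl]-2,2-dimethyl-1,3-dioxolan-4-yl}prop-2-enenitrile | N#C/C=C\[C@H]1OC(C)(C)O[C@@H]1C(=C)O[Si](C)(C)C(C)(C)C
F5 | step 8 | N-(diisobutylaluminio) aldimine of (2Z)-3-{(4R,5S)-5-[1-(tert-butyldimethylsilyloxy)ethenyl]-2,2-dimethyl-1,3-dioxolan-4-yl}prop-2-enal | CC(C)C[Al](CC(C)C)N=C/C=C\[C@H]1OC(C)(C)O[C@@H]1C(=C)O[Si](C)(C)C(C)(C)C
F6 | step 14 | [(1R,2R,5R,6S)-1-(tert-butyldimethylsilyloxy)-2-hydroxy-5,6-(isopropylidenedioxy)cyclohex-3-en-1-yl]methyl benzoate | CC(C)(C)[Si](C)(C)O[C@]1(COC(=O)c3ccccc3)[C@H](O)C=C[C@H]2OC(C)(C)O[C@@H]21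
F7 | step 14 | [(1R,2S,5R,6S)-2-(benzoyloxy)-1-(tert-butyldimethylsilyloxy)-5,6-(isopropylidenedioxy)cyclohex-3-en-1-yl]methyl benzoate | CC(C)(C)[Si](C)(C)O[C@]1(COC(=O)c3ccccc3)[C@@H](OC(=O)c3ccccc3)C=C[C@H]2OC(C)(C)O[C@@H]21
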